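**Retrosynthetic overview**

1. The pyran ring is cut last: C4–O and C5–C1' come from an inverse-demand hetero-Diels–Alder reaction between the ortho-quinone methide (from benzaldehyde and 2,4-diformylphloroglucinol) and the (4E)-alkene of (+)-β-caryophyllene, three components in one operation.
2. (+)-β-Caryophyllene ← methylenation at C8 and C9 epimerisation of a cis-fused (4E)-cyclononenone ← three-carbon ring expansion of a cyclobutane-fused cyclohexanone: samarium diiodide closes a cyclopentanol by forming C7–C8, and the alkoxide at once fragments C4–C8 with loss of a C5 mesylate.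
3. Enabling feature: in the nine-membered ring the methylidene carbon C8 (a latent ketone) and the oxygen-bearing quaternary carbon C4 stand 1,5 to each other, and the chroman-fused bond C4–C5 is a latent (E)-alkene; a temporary C4–C8 bond therefore divides the nine-membered ring into a six-membered ring (C8, C9, C1, C2, C3, C4) and a five-membered ring (C8, C4, C5, C6, C7).
4. Fragmentation precursor ← aldol, oxidation, C-methylation and catalyst-controlled reduction on (1S,6S)-7,7-dimethylbicyclo[4.2.0]octan-2-one ← enantioselective [2+2] photocycloaddition of cyclohexenone and isobutene.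
5. Ring order: cyclobutane (on the six-membered ring of the enone) → transient five-membered ring → nine-membered ring → pyran ring.

Key step: step 8

Assumption: the terpenoid half of the target is (1S,9R), the mirror image of commercial (−)-β-caryophyllene, so the terpene is made de novo; 2,4-diformylphloroglucinol and 3-(tert-butyldimethylsilyloxy)propanal are taken as purchasable; atoms are cited in caryophyllane numbering (C8 methylidene carbon, C1' benzylic carbon) unless a compound's own locants are given.

**Route**

Step 1
Reactants: 1 cyclohex-2-en-1-one; 2 2-methylpropene (isobutene)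
Product: 4 (1S,6S)-7,7-dimethylbicyclo[4.2.0]octan-2-one (cis-fused), via trans-fused photoadduct 3 (not isolated)
Conditions: chiral diarylprolinol-derived 1,3,2-oxazaborolidine·AlBr3 (50 mol %, enantiomer that gives the 6S adduct), excess 2, CH2Cl2, hν (366 nm), −75 °C; then basic Al2O3, CH2Cl2, rt
Reagents that add atoms: none
Why: Enantioselective intermolecular [2+2] photocycloaddition: only the enone bound to the chiral Lewis acid absorbs at 366 nm, the excited complex adds 2 head-to-tail (CMe2 to the β-carbon) on its unshielded face, which sets C6 as S, and alumina epimerises the α-carbon of the trans-fused portion 3 to the stable cis fusion (C1 S).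

Step 2
Reactants: 4 (1S,6S)-7,7-dimethylbicyclo[4.2.0]octan-2-one; 5 3-[(tert-butyldimethylsilyl)oxy]propanal
Product: 6 (1S,6S)-3-{3-[(tert-butyldimethylsilyl)oxy]-1-hydroxypropyl}-7,7-dimethylbicyclo[4.2.0]octan-2-one (epimers at C3 and C1')
Conditions: LiN(iPr)2 (1.1 equiv), THF, −78 °C; then 5; aq NH4Cl
Reagents that add atoms: none
Why: Kinetic deprotonation by the hindered amide takes the C3 methylene and not the cyclobutyl methine C1, and directed aldol addition follows; the two new stereocentres need no control because steps 3 and 4 erase them.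

Step 3
Reactants: 6 aldol adduct
Product: 7 (1S,6S)-3-{3-[(tert-butyldimethylsilyl)oxy]propanoyl}-7,7-dimethylbicyclo[4.2.0]octan-2-one (keto/enol mixture)
Conditions: Dess–Martin periodinane (1.1 equiv), CH2Cl2, 0 °C → rt
Reagents that add atoms: none
Why: Dess–Martin oxidation turns the β-hydroxy ketone into the 1,3-diketone under non-basic conditions, so that retro-aldol cleavage and loss of the silyl ether are avoided.

Step 4
Reactants: 7 1,3-diketone
Product: 8 (1S,3S,6S)-3-{3-[(tert-butyldimethylsilyl)oxy]propanoyl}-3,7,7-trimethylbicyclo[4.2.0]octan-2-one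
Conditions: K2CO3, MeI, acetone, rt
Reagents that add atoms: iodomethane, CI
Why: C-Alkylation of the 1,3-diketone (soft enolate, soft electrophile) builds the quaternary carbon; MeI should approach anti to the cis-fused cyclobutane, on the face that carries H1 and H6, which sets C3 as S, and any minor C3 epimer is removed by chromatography.

Step 5
Reactants: 8 methylated diketone
Product: 10 (1S,3S,6S)-3-[(1R)-1,3-dihydroxypropyl]-3,7,7-trimethylbicyclo[4.2.0]octan-2-one, via silyl ether alcohol 9 (not isolated)
Conditions: (S)-2-methyl-CBS-oxazaborolidine (0.2 equiv), BH3·SMe2 (0.7 equiv), THF, −30 °C; MeOH quench; then HF·pyridine, THF/pyridine, 0 °C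
Reagents that add atoms: none
Why: Corey–Bakshi–Shibata reduction: the catalyst tells the tert-alkyl flank from the CH2 flank of the side-chain ketone and delivers hydride to give the (1'R) carbinol under reagent control, the doubly α-branched ring ketone being far less reactive; fluoride then removes the primary silyl ether.

Step 6
Reactants: 10 keto diol
Product: 11 (1S,3S,6S)-3-[(1R)-1-hydroxy-3-iodopropyl]-3,7,7-trimethylbicyclo[4.2.0]octan-2-one
Conditions: I2, PPh3, imidazole, CH2Cl2, 0 °C
Reagents that add atoms: iodine, II
Why: Garegg–Samuelsson (Appel-type) iodination runs by SN2 on the alkoxyphosphonium ion and is therefore selective for the unhindered primary hydroxyl over the neopentylic secondary one.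

Step 7
Reactants: 11 iodo alcohol
Product: 12 (1R)-3-iodo-1-[(1S,3S,6S)-3,7,7-trimethyl-2-oxobicyclo[4.2.0]octan-3-yl]propyl methanesulfonate
Conditions: MsCl, NEt3, CH2Cl2, −10 °C
Reagents that add atoms: methanesulfonyl chloride, CS(=O)(=O)Cl
Why: Mesylation through sulfene reaches the hindered secondary alcohol with retention at C1'; the quaternary C3 leaves no acidic hydrogen between carbonyl and sulfonate, so β-elimination is blocked.

Step 8
Reactants: 12 iodo keto mesylate
Product: 15 (1S,4E,9S)-4,11,11-trimethylbicyclo[7.2.0]undec-4-en-8-one (cis-fused), via alkylsamarium diiodide 13 (not isolated), via tricyclic samarium alkoxide 14 (not isolated)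
Conditions: SmI2 (2.5 equiv), NiI2 (1 mol %), THF, 0 °C → rt
Reagents that add atoms: none
Why: Two single-electron transfers from divalent samarium reduce the primary C–I bond (far easier to reduce than the mesylate or the dialkyl ketone) to alkylsamarium 13, which adds to the ring carbonyl and so forms the C7–C8 bond and the cis-fused alkoxide 14; the alkoxide then expels the mesylate through the C4–C8 bond (Grob fragmentation), leaving the ketone at C8 and the C4=C5 alkene of 15. The closest known reaction type is the SmI2-promoted sequential intramolecular Barbier cyclisation/Grob fragmentation of iodoalkyl keto mesylates to medium-ring cycloalkenones, together with the base-induced fragmentation of bicyclic 1,3-diol monosulfonates. The five-membered ring closes 5-exo-trig on the carbonyl group, and the nine-membered ring is never closed end to end but uncovered by scission of the bond shared by the six- and five-membered rings (6 + 5 − 2 = 9 ring atoms), so no high dilution is needed. The one new stereocentre, the carbinol carbon C8 of 14, is set by the three-atom tether (cis ring fusion) and disappears again; what is transmitted is the alkene geometry, because the configuration of 12 at the quaternary carbon (C4) and the mesylate carbon (C5) puts methyl and mesylate cis on the cyclopentane, the C5–O bond antiperiplanar to C4–C8 and C6 gauche to the methyl group, which can only give the (4E)-alkene. The step needs carbonyl addition to outrun 3-exo displacement of the mesylate and protonation, which the secondary, neopentylic position of the mesylate and the fast five-membered closure should secure; C1 and C9 take no part and stay as set.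

Step 9
Reactants: 15 cis-fused cyclononenone
Product: 16 (1S,4E,9R)-4,11,11-trimethylbicyclo[7.2.0]undec-4-en-8-one (trans-fused)
Conditions: NaOMe (0.2 equiv), MeOH, rt
Reagents that add atoms: none
Why: Enolisation and reprotonation at C9, the only stereocentre α to the ketone, should drain the cis isomer into the less strained trans-fused bicyclo[7.2.0] ketone under thermodynamic control; C1 and the non-conjugated alkene are untouched.

Step 10
Reactants: 16 trans-fused cyclononenone
Product: 17 (1S,4E,9R)-4,11,11-trimethyl-8-methylidenebicyclo[7.2.0]undec-4-ene, (+)-β-caryophyllene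
Conditions: Ph3PCH3Br, KOtBu, THF, 0 °C → rt
Reagents that add atoms: methyltriphenylphosphonium bromide (as its ylide), C[P+](c1ccccc1)(c1ccccc1)c1ccccc1.[Br-]
Why: Wittig methylenation of the ketone; C9 is already in its thermodynamically preferred configuration, so the basic ylide cannot erode it.

Step 11
Reactants: 17 (+)-β-caryophyllene; 18 benzaldehyde; 19 2,4,6-trihydroxybenzene-1,3-dicarbaldehyde (2,4-diformylphloroglucinol)
Product: 21 target CNP0253700.1, via ortho-quinone methide 20 (not isolated)
Conditions: 18 (1.5 equiv), 19 (1.2 equiv), H2O, 100 °C, sealed tube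
Reagents that add atoms: none
Why: Domino Knoevenagel condensation/inverse-electron-demand hetero-Diels–Alder reaction: 18 and 19 condense at the free ring carbon of 19 to ortho-quinone methide 20, whose O=C–C=C unit adds suprafacially to the strained, electron-rich (4E)-alkene of 17 with oxygen at the more substituted C4, on the outer face of the major ring conformer (the face that is also epoxidised preferentially; gives 4S,5R with C3 and C6 trans) and with phenyl pseudo-equatorial, H-1' trans to H-5 (1'S).

**Compound list**

1 | cyclohex-2-en-1-one | O=C1C=CCCC1 | starting material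
2 | 2-methylpropene (isobutene) | C=C(C)C | starting material
3 | (1R,6S)-7,7-dimethylbicyclo[4.2.0]octan-2-one, trans-fused photoadduct (not isolated) | O=C1CCC[C@H]2[C@H]1CC2(C)C | intermediate
4 | (1S,6S)-7,7-dimethylbicyclo[4.2.0]octan-2-one, cis-fused | O=C1CCC[C@H]2[C@@H]1CC2(C)C | intermediate
5 | 3-[(tert-butyldimethylsilyl)oxy]propanal | O=CCCO[Si](C)(C)C(C)(C)C | starting material
6 | (1S,6S)-3-{3-[(tert-butyldimethylsilyl)oxy]-1-hydroxypropyl}-7,7-dimethylbicyclo[4.2.0]octan-2-one, epimers at C3 and C1' | O=C1C(C(O)CCO[Si](C)(C)C(C)(C)C)CC[C@H]2[C@@H]1CC2(C)C | intermediate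
7 | (1S,6S)-3-{3-[(tert-butyldimethylsilyl)oxy]propanoyl}-7,7-dimethylbicyclo[4.2.0]octan-2-one, keto/enol mixture, C3 not defined | O=C1C(C(=O)CCO[Si](C)(C)C(C)(C)C)CC[C@H]2[C@@H]1CC2(C)C | intermediate
8 | (1S,3S,6S)-3-{3-[(tert-butyldimethylsilyl)oxy]propanoyl}-3,7,7-trimethylbicyclo[4.2.0]octan-2-one | O=C1[C@](C)(C(=O)CCO[Si](C)(C)C(C)(C)C)CC[C@H]2[C@@H]1CC2(C)C | intermediate
9 | (1S,3S,6S)-3-{(1R)-3-[(tert-butyldimethylsilyl)oxy]-1-hydroxypropyl}-3,7,7-trimethylbicyclo[4.2.0]octan-2-one (not isolated) | O=C1[C@](C)([C@H](O)CCO[Si](C)(C)C(C)(C)C)CC[C@H]2[C@@H]1CC2(C)C | intermediate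
10 | (1S,3S,6S)-3-[(1R)-1,3-dihydroxypropyl]-3,7,7-trimethylbicyclo[4.2.0]octan-2-one | O=C1[C@](C)([C@H](O)CCO)CC[C@H]2[C@@H]1CC2(C)C | intermediate
11 | (1S,3S,6S)-3-[(1R)-1-hydroxy-3-iodopropyl]-3,7,7-trimethylbicyclo[4.2.0]octan-2-one | O=C1[C@](C)([C@H](O)CCI)CC[C@H]2[C@@H]1CC2(C)C | intermediate
12 | (1R)-3-iodo-1-[(1S,3S,6S)-3,7,7-trimethyl-2-oxobicyclo[4.2.0]octan-3-yl]propyl methanesulfonate | O=C1[C@](C)([C@H](OS(C)(=O)=O)CCI)CC[C@H]2[C@@H]1CC2(C)C | intermediate
13 | alkylsamarium diiodide derived from 12, C–I replaced by C–SmI2 (not isolated) | O=C1[C@](C)([C@H](OS(C)(=O)=O)CC[Sm](I)I)CC[C@H]2[C@@H]1CC2(C)C | intermediate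
14 | tricyclic diiodosamarium alkoxide, cis-fused cyclopentane on the cyclohexane, with angular O, angular methyl and mesylate cis on the cyclopentane (not isolated) | CS(=O)(=O)O[C@@H]1CC[C@]2(O[Sm](I)I)[C@@]1(C)CC[C@H]1[C@@H]2CC1(C)C | intermediate
15 | (1S,4E,9S)-4,11,11-trimethylbicyclo[7.2.0]undec-4-en-8-one, cis-fused | O=C1CC/C=C(C)/CC[C@H]2[C@@H]1CC2(C)C | intermediate
16 | (1S,4E,9R)-4,11,11-trimethylbicyclo[7.2.0]undec-4-en-8-one, trans-fused | O=C1CC/C=C(C)/CC[C@H]2[C@H]1CC2(C)C | intermediate
17 | (1S,4E,9R)-4,11,11-trimethyl-8-methylidenebicyclo[7.2.0]undec-4-ene, (+)-β-caryophyllene | C=C1CC/C=C(C)/CC[C@H]2[C@H]1CC2(C)C | intermediate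
18 | benzaldehyde | O=Cc1ccccc1 | starting material
19 | 2,4,6-trihydroxybenzene-1,3-dicarbaldehyde (2,4-diformylphloroglucinol) | O=Cc1c(O)c(C=O)c(O)cc1O | starting material
20 | 5-benzylidene-2,4-dihydroxy-6-oxocyclohexa-1,3-diene-1,3-dicarbaldehyde, ortho-quinone methide, alkene geometry not fixed (not isolated) | O=CC1=C(O)C(C=O)=C(O)C(=Cc2ccccc2)C1=O | intermediate
21 | target CNP0253700.1: 5,7-dihydroxy-4-phenylchroman-6,8-dicarbaldehyde fused through its O–C2 and C3 atoms to C4 and C5 of the (1S,9R)-caryophyllane skeleton; 4S,5R,1'S in caryophyllane numbering | C=C1CC[C@@H]2[C@@H](c3ccccc3)c3c(O)c(C=O)c(O)c(C=O)c3O[C@@]2(C)CC[C@H]2[C@H]1CC2(C)C | target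

**Step count**

Total step count: 11. Longest linear sequence: 11 steps (1 → 21).

**Three steps most likely to fail**

Step 8 (key step). What may go wrong: 3-exo displacement of the mesylate by the alkylsamarium (cyclopropane formation) or its protonation may outrun addition to the hindered carbonyl on the concave face, and the trivalent samarium alkoxide may fragment sluggishly while the new ketone is exposed to excess reductant. Fallback, setting out from 11 and coming back at 16: bond formation and fragmentation are separated, and the nucleofuge is introduced only after the ring is closed. The secondary hydroxyl of 11 is capped (Et3SiCl, imidazole) to give triethylsilyl ether F1. SmI2 Barbier cyclisation of F1 (NiI2 cat., THF) forms the same C7–C8 bond and should give tricyclic tertiary alcohol F2. Bu4NF releases tricyclic diol F3, and the secondary hydroxyl alone is mesylated (MsCl, NEt3) to hydroxy mesylate F4. KOtBu in t-BuOH/THF then brings about the classical fragmentation of the potassium alkoxide and equilibrates C9 in the same pot, giving 16.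

Step 4. What may go wrong: insufficient facial discrimination in the C-methylation, since the cyclobutane is three bonds away from C3. The (3R)-epimer would then accompany 8, and because step 5 is catalyst-controlled, that epimer would be carried to the wrong relationship between the quaternary and the carbinol carbon and hence to the (4Z)-alkene in step 8. Fallback, setting out from 7 and coming back at 15: the stereochemical burden is moved from the methylation to the reduction. The methylation is run without regard to selectivity and 8 is separated from its (3R)-epimer F5. F5 is reduced with the (R)-configured CBS catalyst to silyl ether alcohol F6 and desilylated to keto diol F7. Iodination and mesylation as in steps 6 and 7 give iodo alcohol F8 and iodo mesylate F9. F9 has the mirror-image relationship of the quaternary and the mesylate carbon, the only relationship that matters for the fragmentation. Under the conditions of step 8 it should therefore pass through alkylsamarium F10 and tricyclic alkoxide F11 (cyclopentane now on the convex face) to the same ketone 15.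

Step 11. What may go wrong: oligomerisation or hydration of the ortho-quinone methide faster than its capture, addition to the minor ring conformer (giving the diastereomer with the mirror-image chroman part), and acid-promoted transannular cyclisation of 17 at 100 °C, all of which erode the mass balance of 21. Fallback, setting out from 18 and 19 and coming back at 21: the quinone methide is stored as a Mannich base and released slowly without water or acid. Condensation of 19 with 18 and morpholine (EtOH, rt) should give Mannich base F12. Heating F12 with 17 in toluene (110 °C) expels morpholine, regenerates 20 at low stationary concentration and should give 21 after chromatography.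

**Further compounds**

F1 | step 8 | (1S,3S,6S)-3-{(1R)-3-iodo-1-[(triethylsilyl)oxy]propyl}-3,7,7-trimethylbicyclo[4.2.0]octan-2-one | O=C1[C@](C)([C@H](O[Si](CC)(CC)CC)CCI)CC[C@H]2[C@@H]1CC2(C)C
F2 | step 8 | tricyclic tertiary alcohol, Barbier product of F1 with the secondary oxygen as triethylsilyl ether | CC[Si](CC)(CC)O[C@@H]1CC[C@]2(O)[C@@]1(C)CC[C@H]1[C@@H]2CC1(C)C
F3 | step 8 | tricyclic diol, both hydroxyls cis to the angular methyl | O[C@@H]1CC[C@]2(O)[C@@]1(C)CC[C@H]1[C@@H]2CC1(C)C
F4 | step 8 | tricyclic hydroxy mesylate, protonated form of 14 | CS(=O)(=O)O[C@@H]1CC[C@]2(O)[C@@]1(C)CC[C@H]1[C@@H]2CC1(C)C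
F5 | step 4 | (1S,3R,6S)-3-{3-[(tert-butyldimethylsilyl)oxy]propanoyl}-3,7,7-trimethylbicyclo[4.2.0]octan-2-one | O=C1[C@@](C)(C(=O)CCO[Si](C)(C)C(C)(C)C)CC[C@H]2[C@@H]1CC2(C)C
F6 | step 4 | (1S,3R,6S)-3-{(1S)-3-[(tert-butyldimethylsilyl)oxy]-1-hydroxypropyl}-3,7,7-trimethylbicyclo[4.2.0]octan-2-one (not isolated) | O=C1[C@@](C)([C@@H](O)CCO[Si](C)(C)C(C)(C)C)CC[C@H]2[C@@H]1CC2(C)C
F7 | step 4 | (1S,3R,6S)-3-[(1S)-1,3-dihydroxypropyl]-3,7,7-trimethylbicyclo[4.2.0]octan-2-one | O=C1[C@@](C)([C@@H](O)CCO)CC[C@H]2[C@@H]1CC2(C)C
F8 | step 4 | (1S,3R,6S)-3-[(1S)-1-hydroxy-3-iodopropyl]-3,7,7-trimethylbicyclo[4.2.0]octan-2-one | O=C1[C@@](C)([C@@H](O)CCI)CC[C@H]2[C@@H]1CC2(C)C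
F9 | step 4 | (1S)-3-iodo-1-[(1S,3R,6S)-3,7,7-trimethyl-2-oxobicyclo[4.2.0]octan-3-yl]propyl methanesulfonate | O=C1[C@@](C)([C@@H](OS(C)(=O)=O)CCI)CC[C@H]2[C@@H]1CC2(C)C
F10 | step 4 | alkylsamarium diiodide derived from F9 (not isolated) | O=C1[C@@](C)([C@@H](OS(C)(=O)=O)CC[Sm](I)I)CC[C@H]2[C@@H]1CC2(C)C
F11 | step 4 | tricyclic diiodosamarium alkoxide from F10, cyclopentane on the face opposite the cyclobutane (not isolated) | CS(=O)(=O)O[C@H]1CC[C@@]2(O[Sm](I)I)[C@]1(C)CC[C@H]1[C@@H]2CC1(C)C
F12 | step 11 | 2,4,6-trihydroxy-5-[morpholin-4-yl(phenyl)methyl]benzene-1,3-dicarbaldehyde, racemic at the benzylic carbon | O=Cc1c(O)c(C=O)c(O)c(C(c2ccccc2)N2CCOCC2)c1O
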